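In this stirred vessel Z is fed in over a few minutes to J, X and Q, and two of us disputed what a larger charge of Q would do to G, the species formed on the way to D.

| flask | Z | J | X | Q | remark | time |
|---|---|---|---|---|---|---|
| Saturday's | 12 mM (fed, over 4.0 min) | 30 mM | 2.3 mM | 0.060 mM | run made earlier |  |
| flask | 12 mM (fed, over 4.0 min) | 30.0 mM | 2.3 mM | 0.12 mM |  | 30 h |

- Saturday's (time / h: G / %, D / %): 1.33: 21, 6; 2.50: 14, 10; 4.00: 7, 12; 5.00: 5, 13; 6.00: 0, 21; 8.00: 0, 15; 10.0: 0, 16

(standard deviation of a reading: 2 percentage points)

- the analysis behind the earlier runs scatters by 2 percentage points, standard deviation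
- no earlier run changes the charge of Q; that part of a forecast is a guess

* time up to 30 h at which G stands highest
* the amount of G, in percent of the Z charged, at that time
* the first time at which G reaches 11%, in the same percent

The first of us, who made the forecast, reads Saturday's G as a stock in decay, holds that “G forms quickly, mostly before the first sample”, and gives 35% at 0.4 h, with the asked level reached at 0.1 h.

The second, speaking here, reckons from D instead. Saturday's Q was 0.500% of the Z charge, yet D read 6% at 1.33 h, so I carry the turnover rate, the D made per hour by each Q charged, here a reading from that one scattered sampling, 9.02 h⁻¹. That it holds for the new charge is a guess, since no earlier run changes Q. The flask's Q is 1.00% of Z, twice Saturday's share. In Saturday's run G and D together read 27.0% at that first sampling, which I take as a ceiling for the flask, an assumption of mine, and the forecast's peak stands above it. The flask's peak should be that ceiling less the D already made. No reading shows its time, so I guess 0.665 h, the middle of the unseen stretch, and get 21.0%, well below the forecast.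

The flask gives G highest at 0.695 h, at 21.6%, and reaches the asked level at 0.176 h.

    J + L → Q + D (k = 0.0970 L mol⁻¹ s⁻¹)
    Q + G ⇌ L (K = 37000 L mol⁻¹, k = 14.0 L mol⁻¹ s⁻¹)
    Z + J → E (k = 0.0220 L mol⁻¹ s⁻¹)
    Z + X ⇌ X + G (K = 2.50, k = 0.140 L mol⁻¹ s⁻¹)

At the best time in the flask L, the resting state of Q, held 93.4% of the Q charged. For the flask the turnover rate gives 6.28% of D by then, more than the 4.79% that stood. The decay view keeps Saturday's tail, where G read 7% and then 5%.

In the neighbour charged with 0.30 mM of Q, the same turnover rate takes 15.0% from the ceiling by 0.665 h, leaving 12.0%. The computed peak there is 15.4%.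

Readings and results are simulated from invented constants; the scatter is artificial.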